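**Plan**
- Retrosynthesis: after removal of seven O-methyl groups, both diaryl ether links are cut on their ring-carbon side, each into a phenol oxygen and a carboxyl-bearing arene carbon. These are the bond from the phloroglucinol-ring oxygen to C-1 of the central ring and the bond from O-4 of the central ring to C-5 of the benzene-1,2,3-triol ring.
- Enabling feature: each bridging oxygen sits on a ring carbon lying between two oxygenated carbons (C-1 of the 2,4,6-trihydroxyphenoxy ring, C-4 of the central ring). It is bonded to the carbon para to the equally flanked oxygen of the next ring (C-1 of the central ring, C-5 of the pyrogallol ring). The three rings are therefore one 2,6-dioxygenated 1,4-phenylene oxide unit repeated head to tail.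
- Forward: no ring is formed. In one electrolysis 2,4,6-trimethoxyphenol 1 takes up two molecules of syringic acid 2 with loss of two CO2, through dimer phenol 3, to give the heptamethyl ether 4. BBr3 then frees the eight phenols of target 5.
- Stereochemistry: the target is achiral and has no stereocentre, so nothing has to be set or preserved.

Key step: step 1

Remark: because the target has no stereocentre, the structure drawn is its only stereoisomer. The route has only two steps, so the risk section treats both rather than three.

**Step 1**
Reactants: 1 2,4,6-trimethoxyphenol; 2 syringic acid (2 equivalents)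
Product: 4 4-[2,6-dimethoxy-4-(2,4,6-trimethoxyphenoxy)phenoxy]-2,6-dimethoxyphenol, via dimer phenol 3 (not isolated)
Conditions: undivided cell, graphite anode, Pt cathode, constant current at low current density (about 4 F per mol of 1), Bu4NBF4, 2,6-lutidine, dry MeCN, 0 °C to rt, Ar; 2 added by syringe pump as its lutidinium salt; then aq NaHCO3 wash and chromatography
Reagents that add atoms: none
Why: Proposed new method: at the anode 1 and the syringate should each lose one electron and a proton to give aryloxyl radicals; the radical of 1, whose two ortho carbons and para carbon all carry methoxy groups, can bond productively only through oxygen and does so at the carboxyl-bearing para carbon of the syringate radical, and the resulting 4-aryloxy-4-carboxycyclohexa-2,5-dienone rearomatises by loss of CO2 to the 4-aryloxy-2,6-dimethoxyphenol 3, which enters the same cycle with the second syringate to give 4. The closest known reactions are the oxidative decarboxylative polymerisation of syringic acid to poly(2,6-dimethoxy-1,4-phenylene oxide) and the oxidative C–O polymerisation of 2,6-disubstituted phenols; what is new is halting a capped chain at a defined length of three rings. No ring is closed and no stereocentre is created, the two new skeletal bonds being the aryl C–O bonds from the cap oxygen to C-1 of the middle ring and from O-4 of the middle ring to C-1 of the terminal ring. The step needs O- over C-coupling, para regiochemistry, cross- over self-coupling and control of chain length. The first two are secured by the substrate, since every ortho position is methoxylated and CO2 is a traceless leaving group that makes only attack at the syringate para carbon irreversible, whereas O–C bonds formed at the methoxy- or aryloxy-bearing para carbons of 1, 3 and 4 give quinone ketals that revert. Cross-coupling should be favoured because the radicals of 1, 3 and 4 are persistent and form more easily than that of the slowly fed, carboxyl-deactivated 2, while chain length is set by the 1:2 stoichiometry and the charge passed, with carboxyl-terminated self-oligomers of 2 removed by the bicarbonate wash and recovered 1 and 3 returned to the next electrolysis.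

**Step 2**
Reactants: 4 4-[2,6-dimethoxy-4-(2,4,6-trimethoxyphenoxy)phenoxy]-2,6-dimethoxyphenol
Product: 5 5-[2,6-dihydroxy-4-(2,4,6-trihydroxyphenoxy)phenoxy]benzene-1,2,3-triol
Conditions: BBr3 (excess), CH2Cl2, −78 °C to rt, Ar; then degassed H2O, 0 °C; EtOAc extraction, Sephadex LH-20 or reversed-phase purification under Ar
Reagents that add atoms: none
Why: Lewis-acid-mediated aryl methyl ether cleavage, in which BBr3 coordinates each methoxy oxygen and bromide attacks the methyl carbon in an SN2 step, so the aryl–O bonds, including the two diaryl ether links that offer no alkyl carbon, should stay intact and hydrolytic work-up frees all eight phenols.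

**Compound list**
1 | 2,4,6-trimethoxyphenol | COc1cc(OC)c(O)c(OC)c1 | starting material
2 | syringic acid (4-hydroxy-3,5-dimethoxybenzoic acid) | COc1cc(C(=O)O)cc(OC)c1O | starting material
3 | 2,6-dimethoxy-4-(2,4,6-trimethoxyphenoxy)phenol (dimer phenol) | COc1cc(OC)c(Oc2cc(OC)c(O)c(OC)c2)c(OC)c1 | intermediate
4 | 4-[2,6-dimethoxy-4-(2,4,6-trimethoxyphenoxy)phenoxy]-2,6-dimethoxyphenol | COc1cc(OC)c(Oc2cc(OC)c(Oc3cc(OC)c(O)c(OC)c3)c(OC)c2)c(OC)c1 | intermediate
5 | 5-[2,6-dihydroxy-4-(2,4,6-trihydroxyphenoxy)phenoxy]benzene-1,2,3-triol | Oc1cc(O)c(Oc2cc(O)c(Oc3cc(O)c(O)c(O)c3)c(O)c2)c(O)c1 | target

**Step count and risks**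
Total step count: 2
Longest linear sequence: 2 steps

Steps most likely to fail (both steps of the route, riskiest first):

1. Step 1 (new method). What may go wrong:
- Loss of chain-length control, with growth stopping after one syringate unit or running on past two.
- Self-coupling of syringate radicals before they meet a cap-derived radical.
- Two-electron over-oxidation of the electron-rich rings to quinones.

Fallback with known chemistry: it sets out from 1 and forms the two ether bonds one at a time by copper-catalysed Ullmann diaryl ether coupling. Commercial 4-bromo-2,6-dimethoxyphenol is O-benzylated (BnBr, K2CO3, DMF) to 2-(benzyloxy)-5-bromo-1,3-dimethoxybenzene F1. Coupling of 1 with F1 (CuI, picolinic acid, K3PO4, DMSO, about 100 °C) should give 2-(benzyloxy)-1,3-dimethoxy-5-(2,4,6-trimethoxyphenoxy)benzene F2. Hydrogenolysis (H2, Pd/C, EtOAc) then gives the dimer phenol 3, isolated this time. A second coupling of 3 with F1 under the same conditions should give 2-(benzyloxy)-5-[2,6-dimethoxy-4-(2,4,6-trimethoxyphenoxy)phenoxy]-1,3-dimethoxybenzene F3. A second hydrogenolysis brings the sequence back to the route at 4.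

2. Step 2. What may go wrong:
- Incomplete cleavage of the flanked methyl ethers.
- Air oxidation of the electron-rich polyphenol during aqueous work-up and chromatography, which makes partially methylated material hard to remove.

Fallback: it sets out from 4 and changes the end game to capture and release through a stable derivative. After the BBr3 treatment the volatiles are removed and the crude polyphenol is acetylated at once (Ac2O, pyridine, cat. DMAP). This should give the air-stable octaacetate 5-[2,6-diacetoxy-4-(2,4,6-triacetoxyphenoxy)phenoxy]benzene-1,2,3-triyl triacetate F4, which can be purified on silica and freed from under-demethylated material. Acid-catalysed transesterification (catalytic HCl generated from AcCl in degassed MeOH, rt, Ar) then releases the phenols and returns to the route at 5.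

**Further compounds**
F1 | step 1 | 2-(benzyloxy)-5-bromo-1,3-dimethoxybenzene | COc1cc(Br)cc(OC)c1OCc2ccccc2
F2 | step 1 | 2-(benzyloxy)-1,3-dimethoxy-5-(2,4,6-trimethoxyphenoxy)benzene | COc1cc(OC)c(Oc2cc(OC)c(OCc3ccccc3)c(OC)c2)c(OC)c1
F3 | step 1 | 2-(benzyloxy)-5-[2,6-dimethoxy-4-(2,4,6-trimethoxyphenoxy)phenoxy]-1,3-dimethoxybenzene | COc1cc(OC)c(Oc2cc(OC)c(Oc3cc(OC)c(OCc4ccccc4)c(OC)c3)c(OC)c2)c(OC)c1
F4 | step 2 | 5-[2,6-diacetoxy-4-(2,4,6-triacetoxyphenoxy)phenoxy]benzene-1,2,3-triyl triacetate | CC(=O)Oc1cc(OC(C)=O)c(Oc2cc(OC(C)=O)c(Oc3cc(OC(C)=O)c(OC(C)=O)c(OC(C)=O)c3)c(OC(C)=O)c2)c(OC(C)=O)c1
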